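The constants used here were set for the occasion; the flask was simulated.

I decided to follow this flask by the fraction of reagent left, f, and not by the target made.

    starting material + reagent → target (k1 = 40 L mol⁻¹ s⁻¹)
    starting material + 2 reagent → side product (k2 = 740 L² mol⁻² s⁻¹)
    crystals ⇌ target, rate k3*(cs3 - [target]) while solid is left; crystals form when [target] > cs3 (cs3 = 1.4 mM, k3 = 3.4 s⁻¹)

starting material 2.0 mM; reagent 1.40 mM; time 2.0 h

- why nothing more happens at 2.0 h, or that something still does (it is still moving / the reagent has run out first / all of the starting material has reacted)
- conversion of starting material at 2.0 h
- amount of target at 2.0 h, in percent of the starting material charged

- what is said of target includes crystals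
- for a step with 2 of a species take k times the square, and two of it per event
- crystals is a solid; its amount is given per volume of the solution
- the reaction counts as stopped when no species that holds the starting material changes by six tenths of a point or more over the second half of the time
- run time (flask): 2.0 h

The reagent charge, 1.40 mM, stood below the 2.0 mM of starting material, and each event takes at least one reagent, so I took reagent as the limiting reagent. In the first instants the main step was quick: by it alone, with the charges as given, starting material has a half-life of 0.21 min, short against the 2.0 h allowed. Reagent then went 19 times faster by the main step than by the side step.

Starting material stands in both rates, so it drops out of their ratio. The side step runs beside the main step in the proportion ρ[reagent], where ρ, the side constant over the main constant, is 18.5 L mol⁻¹. As f fell, the main step's lead grew as one over f, and at f = 0.5 it stood at 38.6.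

Taking each reagent lost as lost to the main step, which led by the ratio above, I summed ρ[reagent] as the reagent fell from its charge to zero, and this gave my estimate of the side charge S, the side product made by the end of the reagent: ρ times the square of the reagent charge, halved, 0.0181 mM. Each side event takes two reagent, so target is the reagent charge less two S, 1.36 mM. That is under the solubility of 1.4 mM, so I expected no crystals. I reckoned 69.1 % conversion and 68.2 % target.

The forecast said the reagent has run out first, with 69.1 % conversion and 68.3 % target, against my 68.2 %. Of its conversion it said: “slightly less because the side route uses two reagent per event”.

The flask gave the reagent has run out first, with 69.1 % conversion and 68.2 % target. Its reagent stood at 0 % of its charge at 2.00 h. S over the starting material charged is 0.905 %, and this flask held 0.876 % side product. For the neighbour flask charged with 0.84 mM of reagent, S comes to 0.006527 mM, or 0.326 % of the starting material charged, and that neighbour held 0.320 % side product at 2.00 h.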